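**Retrosynthetic overview**

1. The butenolide is closed last by ring-closing metathesis of an allyl acrylate. That acrylate comes from an asymmetric Morita–Baylis–Hillman reaction on a C12 aldehyde (sets C12). C8=CH2 comes from a C8 ketone; C11/C12 come from an aldol condensation at C9 followed by a face-selective hydrogenation (sets C9).
2. C3–OH comes from a C3 ketone, itself the Nef product of a C3 nitro group: the carbinol carbon is carried as a carbon nucleophile (polarity reversal).
3. Key disconnection, ring A: a formal [3+3] union of γ-nitro aldehyde 7 (donor carbons C3 and C5) with dienone 10 (acceptor carbons C2 and C10) forms C2–C3 and C5–C10. Ring B closes in the same pot by aldol condensation (C6=C7). Ring order: A, then B, then butenolide.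
4. Enabling feature: C8 of ring B, which ends as the exocyclic methylene carbon, is a ketone whose conjugation through C9=C10–C1=C2 makes both C10 (β) and C2 (δ) electrophilic. The quaternary C4 keeps the nitronate carbon C3 apart from the enamine carbon C5 (C6 aldehyde).
5. Fragments: 7 (C4 set by iminium catalysis) in three steps from hydroxyacetone; 10 in one step from 4-methoxypent-3-en-2-one.

Key step: step 5

Remark: labdane numbering is used (ring A: C1–C5, C10; ring B: C5–C10; side chain C11, C12; butenolide C13–C16); the target as drawn is 3R,4S,5S,9R,10S,12R, so the C4 methyl is axial and cis to the C10 methyl and the CH2OH is equatorial, and the route is built for this arrangement.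

**Route**

Step 1
Reactants: 1 hydroxyacetone; 2 tert-butyl(chloro)diphenylsilane
Product: 3 1-[(tert-butyldiphenylsilyl)oxy]propan-2-one
Conditions: imidazole, CH2Cl2, 0 °C to rt
Reagents that add atoms: tert-butyl(chloro)diphenylsilane (2), CC(C)(C)[Si](Cl)(c1ccccc1)c1ccccc1
Why: Imidazole-mediated O-silylation of the primary alcohol gives a TBDPS ether that should survive every later step up to the final deprotection; no stereocentre is formed.

Step 2
Reactants: 3 1-[(tert-butyldiphenylsilyl)oxy]propan-2-one; 4 (triphenylphosphoranylidene)acetaldehyde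
Product: 5 (2E)-4-[(tert-butyldiphenylsilyl)oxy]-3-methylbut-2-enal
Conditions: PhMe, 110 °C
Reagents that add atoms: (triphenylphosphoranylidene)acetaldehyde (4), O=CC=P(c1ccccc1)(c1ccccc1)c1ccccc1
Why: Wittig olefination of the activated α-silyloxy ketone with the stabilised formyl ylide should give the trisubstituted enal, with the E isomer (CHO trans to CH2OSi) favoured and purified by chromatography.

Step 3
Reactants: 5 (2E)-4-[(tert-butyldiphenylsilyl)oxy]-3-methylbut-2-enal; 6 nitromethane
Product: 7 (3R)-3-{[(tert-butyldiphenylsilyl)oxy]methyl}-3-methyl-4-nitrobutanal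
Conditions: (S)-α,α-diphenylprolinol trimethylsilyl ether (20 mol%), PhCO2H (20 mol%), MeNO2 (5 equiv), MeOH, rt
Reagents that add atoms: nitromethane (6), C[N+](=O)[O-]
Why: Iminium-catalysed conjugate addition of nitromethane to a β,β-disubstituted enal (Hayashi-type construction of an all-carbon quaternary centre); the (S)-catalyst shields one face of the s-trans E-iminium ion, so nitromethane should add anti to the diphenyl(silyloxy)methyl group and give the (R) centre that becomes C4.

Step 4
Reactants: 8 (3E)-4-methoxypent-3-en-2-one; 9 vinylmagnesium bromide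
Product: 10 (3E)-4-methylhexa-3,5-dien-2-one
Conditions: THF, −78 to 0 °C; then 1 M HCl, 0 °C
Reagents that add atoms: vinylmagnesium bromide (9), C=C[Mg]Br
Why: 1,2-Addition of the Grignard reagent to the vinylogous ester and acid-induced loss of methanol (Stork–Danheiser-type transposition; because the acetylacetone skeleton is symmetric, 1,2- and 1,4-addition converge) should give the thermodynamically favoured E dienone.

Step 5
Reactants: 7 (3R)-3-{[(tert-butyldiphenylsilyl)oxy]methyl}-3-methyl-4-nitrobutanal; 10 (3E)-4-methylhexa-3,5-dien-2-one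
Product: 13 trans-fused bicyclic nitro enone (3R,4R,5S,10S; C8 ketone; C6=C7; equatorial C3 nitro; axial C4 methyl cis to the C10 methyl; equatorial CH2OTBDPS), via enone aldehyde 11 (not isolated), via ring A keto aldehyde 12 (not isolated)
Conditions: one pot: 1,1,3,3-tetramethylguanidine (0.2 equiv), CH2Cl2, 0 °C to rt; then (S)-α,α-diphenylprolinol trimethylsilyl ether (0.2 equiv), PhCO2H (0.4 equiv), 40 °C; then p-TsOH·H2O (0.3 equiv), 40 °C
Reagents that add atoms: (3E)-4-methylhexa-3,5-dien-2-one (10), CC(=O)/C=C(\C)C=C
Why: Proposed new method: a one-pot formal [3+3] annulation with Robinson closure, closest to amine-catalysed Michael/Michael/aldol-condensation triple cascades and to nitronate 1,6-additions to dienones, in which the guanidine first generates the C3 nitronate of 7, which adds to the unhindered δ-terminus C2 of 10 (forms C2–C3) and, after reprotonation to the conjugated enone 11, leaves C10 as the β-carbon of the same C8 ketone. The prolinol catalyst then converts the C6 aldehyde into its enamine, whose C5 attacks C10 in a 6-exo-trig Michael addition through a chair with the enamine arm, the enone arm and the CH2OTBDPS group equatorial (forms C5–C10, closes ring A, gives 12). Acid then closes ring B by 6-(enolexo)-exo-trig aldol condensation of the C7 methyl-ketone carbon onto C6. C5 is set by the catalyst (attack on the enamine face away from the diphenyl(silyloxy)methyl group, matched with the C4 centre brought in by 7), C10 by the chair (methyl axial, anti to H5), and the C3 nitro epimers equilibrate to the equatorial one and do not matter because C3 becomes a ketone. The step needs chemoselectivity between two donors and two acceptor sites: the nitronate is formed under base alone and takes the terminal CH2 because C10 is β,β-disubstituted, and the amine catalyst is added only after the base has been buffered by the acid, which should exclude the crossed annulation and an uncatalysed background cyclisation. Both ring A bonds thus arise from the C8 carbonyl acting twice as a vinylogous acceptor, with the quaternary C4 holding the two donor carbons apart.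

Step 6
Reactants: 13 bicyclic nitro enone; 14 potassium peroxymonosulfate (active component of Oxone)
Product: 15 bicyclic ene-dione (4S,5S,10S; C3 ketone; C8 enone)
Conditions: NaOH (1.2 equiv), MeOH/H2O, 0 °C; then Oxone (2KHSO5·KHSO4·K2SO4), Na2HPO4, 0 °C to rt
Reagents that add atoms: potassium peroxymonosulfate (14), [K+].[O-]S(=O)(=O)OO
Why: Oxidative Nef reaction: the C3 nitronate is oxidised at carbon by peroxymonosulfate and collapses with loss of nitrite to the C3 ketone, while the electron-poor enone C=C should be inert to this electrophilic oxidant; the C3 stereocentre is deliberately erased here.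

Step 7
Reactants: 15 bicyclic ene-dione
Product: 16 hydroxy enone (3R,4S,5S,10S; equatorial C3–OH)
Conditions: NaBH4 (0.5 equiv), MeOH/CH2Cl2 (1:1), −78 °C
Reagents that add atoms: none
Why: Chemoselective borohydride reduction of a saturated ketone beside a conjugated enone at low temperature (Ward-type selectivity); hydride should attack C3 along the axial trajectory, on the face opposite the axial C4 methyl, which gives the equatorial (3R) alcohol.

Step 8
Reactants: 16 hydroxy enone; 17 tert-butyldimethylsilyl trifluoromethanesulfonate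
Product: 18 bis-silyl enone (C3–OTBS; stereocentres as in 16)
Conditions: 2,6-lutidine, CH2Cl2, −40 to 0 °C
Reagents that add atoms: tert-butyldimethylsilyl trifluoromethanesulfonate (17), CC(C)(C)[Si](C)(C)OS(=O)(=O)C(F)(F)F
Why: Silylation of the hindered neopentyl secondary alcohol with the silyl triflate protects C3–OH against the enolate chemistry that follows; no stereocentre is touched.

Step 9
Reactants: 18 bis-silyl enone; 19 ethyl glyoxylate
Product: 22 cross-conjugated alkylidene keto ester (C9=C11; E/Z mixture is inconsequential), via aldol adduct 20 (not isolated), via mesylate 21 (not isolated)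
Conditions: LDA (1.1 equiv), THF, −78 °C; then 19; then MsCl, −78 to 0 °C; then DBU, rt
Reagents that add atoms: ethyl glyoxylate (19), CCOC(=O)C=O
Why: Kinetic deprotonation of the enone at the α′-carbon C9 gives the cross-conjugated lithium enolate, and its aldol addition to the glyoxylate aldehyde followed by mesylation and E1cB elimination amounts to an aldol condensation that installs C11 and C12.

Step 10
Reactants: 22 alkylidene keto ester
Product: 23 saturated keto ester (3R,4S,5S,9S,10R by CIP rules; CH2CO2Et at C9 equatorial and cis to the C10 methyl)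
Conditions: H2 (1 atm), 10% Pd/C, EtOAc, rt
Reagents that add atoms: none
Why: Heterogeneous hydrogenation saturates both conjugated C=C bonds (C6=C7 and C9=C11); hydrogen should be delivered to C9 from the face opposite the axial C10 methyl, so the side chain ends equatorial and cis to that methyl, which is also the more stable C9 epimer.

Step 11
Reactants: 23 saturated keto ester; 24 dibromomethane
Product: 25 exocyclic methylene ester (3R,4S,5S,9R,10S)
Conditions: Zn, CH2Br2, TiCl4, THF/CH2Cl2, 0 °C to rt
Reagents that add atoms: dibromomethane (24), BrCBr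
Why: Takai–Lombardo methylenation converts the hindered, enolisable C8 ketone into C8=CH2 without base, so C9 should not epimerise and the ester should be untouched.

Step 12
Reactants: 25 exocyclic methylene ester
Product: 26 C12 aldehyde (stereocentres as in 25)
Conditions: DIBAL-H (1.1 equiv), CH2Cl2, −78 °C; Rochelle salt work-up
Reagents that add atoms: none
Why: Partial reduction of the ester by DIBAL-H at −78 °C should stop at the aluminium hemiacetal, which releases the aldehyde on work-up.

Step 13
Reactants: 26 C12 aldehyde; 27 1,1,1,3,3,3-hexafluoropropan-2-yl acrylate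
Product: 28 Morita–Baylis–Hillman adduct (12R; hexafluoroisopropyl 2-methylidene-3-hydroxy ester)
Conditions: β-isocupreidine (20 mol%), DMF, −55 °C
Reagents that add atoms: 1,1,1,3,3,3-hexafluoropropan-2-yl acrylate (27), C=CC(=O)OC(C(F)(F)F)C(F)(F)F
Why: β-Isocupreidine-catalysed asymmetric Morita–Baylis–Hillman reaction with the activated acrylate (Hatakeyama conditions); the catalyst, not the remote ring stereocentres, controls the aldehyde face and is expected to give the (12R) carbinol.

Step 14
Reactants: 28 Morita–Baylis–Hillman adduct; 29 allyl alcohol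
Product: 30 allyl 2-methylidene-3-hydroxy ester (12R)
Conditions: allyl alcohol (solvent), Et3N, rt
Reagents that add atoms: allyl alcohol (29), C=CCO
Why: Amine-promoted transesterification of the activated hexafluoroisopropyl ester installs the second alkene for ring closure without touching the silyl ethers or C12.

Step 15
Reactants: 30 allyl ester
Product: 31 bis-silyl butenolide (3R,4S,5S,9R,10S,12R)
Conditions: second-generation Grubbs catalyst (10 mol%), PhMe, 80 °C
Reagents that add atoms: none
Why: Ring-closing metathesis of the allyl acrylate forms the five-membered butenolide with its trisubstituted C13=C14 bond and releases ethylene; the hindered 1,1-disubstituted C8 methylene should not engage.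

Step 16
Reactants: 31 bis-silyl butenolide
Product: 32 target, 3-[(1R)-1-hydroxy-2-[(1R,4aS,5S,6R,8aS)-6-hydroxy-5-(hydroxymethyl)-5,8a-dimethyl-2-methylidenedecahydronaphthalen-1-yl]ethyl]furan-2(5H)-one
Conditions: HF·pyridine, THF/pyridine, 0 °C to rt
Reagents that add atoms: none
Why: Fluoride cleavage of both silyl ethers under buffered acidic conditions should spare the base-sensitive butenolide and the exocyclic alkene; no stereocentre is affected.

**Compound list**

1 | hydroxyacetone | CC(=O)CO | starting material
2 | tert-butyl(chloro)diphenylsilane | CC(C)(C)[Si](Cl)(c1ccccc1)c1ccccc1 | starting material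
3 | 1-[(tert-butyldiphenylsilyl)oxy]propan-2-one | CC(=O)CO[Si](c1ccccc1)(c1ccccc1)C(C)(C)C | intermediate
4 | (triphenylphosphoranylidene)acetaldehyde | O=CC=P(c1ccccc1)(c1ccccc1)c1ccccc1 | starting material
5 | (2E)-4-[(tert-butyldiphenylsilyl)oxy]-3-methylbut-2-enal | O=C/C=C(\C)CO[Si](c1ccccc1)(c1ccccc1)C(C)(C)C | intermediate
6 | nitromethane | C[N+](=O)[O-] | starting material
7 | (3R)-3-{[(tert-butyldiphenylsilyl)oxy]methyl}-3-methyl-4-nitrobutanal | O=CC[C@@](C)(CO[Si](c1ccccc1)(c1ccccc1)C(C)(C)C)C[N+](=O)[O-] | intermediate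
8 | (3E)-4-methoxypent-3-en-2-one | CO/C(C)=C/C(C)=O | starting material
9 | vinylmagnesium bromide | C=C[Mg]Br | starting material
10 | (3E)-4-methylhexa-3,5-dien-2-one | CC(=O)/C=C(\C)C=C | intermediate
11 | (3R,7E)-3-{[(tert-butyldiphenylsilyl)oxy]methyl}-3,7-dimethyl-4-nitro-9-oxodec-7-enal (epimers at the nitro carbon) | O=CC[C@@](C)(CO[Si](c1ccccc1)(c1ccccc1)C(C)(C)C)C(CC/C(C)=C/C(C)=O)[N+](=O)[O-] | intermediate
12 | (1S,2R,3R,6S)-2-{[(tert-butyldiphenylsilyl)oxy]methyl}-2,6-dimethyl-3-nitro-6-(2-oxopropyl)cyclohexane-1-carbaldehyde | O=C[C@@H]1[C@@](C)(CO[Si](c2ccccc2)(c2ccccc2)C(C)(C)C)[C@H]([N+](=O)[O-])CC[C@@]1(C)CC(C)=O | intermediate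
13 | (4aS,5R,6R,8aS)-5-{[(tert-butyldiphenylsilyl)oxy]methyl}-5,8a-dimethyl-6-nitro-4a,5,6,7,8,8a-hexahydronaphthalen-2(1H)-one | O=C1C=C[C@@H]2[C@@](C)(CO[Si](c3ccccc3)(c3ccccc3)C(C)(C)C)[C@H]([N+](=O)[O-])CC[C@@]2(C)C1 | intermediate
14 | potassium peroxymonosulfate (active component of Oxone) | [K+].[O-]S(=O)(=O)OO | starting material
15 | (4aS,5S,8aS)-5-{[(tert-butyldiphenylsilyl)oxy]methyl}-5,8a-dimethyl-4a,7,8,8a-tetrahydronaphthalene-2,6(1H,5H)-dione | O=C1C=C[C@@H]2[C@@](C)(CO[Si](c3ccccc3)(c3ccccc3)C(C)(C)C)C(=O)CC[C@@]2(C)C1 | intermediate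
16 | (4aS,5S,6R,8aS)-5-{[(tert-butyldiphenylsilyl)oxy]methyl}-6-hydroxy-5,8a-dimethyl-4a,5,6,7,8,8a-hexahydronaphthalen-2(1H)-one | O=C1C=C[C@@H]2[C@@](C)(CO[Si](c3ccccc3)(c3ccccc3)C(C)(C)C)[C@H](O)CC[C@@]2(C)C1 | intermediate
17 | tert-butyldimethylsilyl trifluoromethanesulfonate | CC(C)(C)[Si](C)(C)OS(=O)(=O)C(F)(F)F | starting material
18 | C3 tert-butyldimethylsilyl ether of 16 | O=C1C=C[C@@H]2[C@@](C)(CO[Si](c3ccccc3)(c3ccccc3)C(C)(C)C)[C@H](O[Si](C)(C)C(C)(C)C)CC[C@@]2(C)C1 | intermediate
19 | ethyl glyoxylate | CCOC(=O)C=O | starting material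
20 | C9 aldol adduct of 18 (ethyl 2-hydroxyacetate side chain at C9; isomer mixture) | O=C1C=C[C@@H]2[C@@](C)(CO[Si](c3ccccc3)(c3ccccc3)C(C)(C)C)[C@H](O[Si](C)(C)C(C)(C)C)CC[C@@]2(C)C1C(O)C(=O)OCC | intermediate
21 | methanesulfonate of 20 | O=C1C=C[C@@H]2[C@@](C)(CO[Si](c3ccccc3)(c3ccccc3)C(C)(C)C)[C@H](O[Si](C)(C)C(C)(C)C)CC[C@@]2(C)C1C(OS(C)(=O)=O)C(=O)OCC | intermediate
22 | ethyl 2-[2-oxo-1(2H)-naphthalenylidene]acetate derivative of 18 (C9=C11; ring stereocentres as in 18) | O=C1C=C[C@@H]2[C@@](C)(CO[Si](c3ccccc3)(c3ccccc3)C(C)(C)C)[C@H](O[Si](C)(C)C(C)(C)C)CC[C@@]2(C)C1=CC(=O)OCC | intermediate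
23 | saturated keto ester (C8 ketone; CH2CO2Et at C9 equatorial, cis to the C10 methyl) | O=C1CC[C@@H]2[C@@](C)(CO[Si](c3ccccc3)(c3ccccc3)C(C)(C)C)[C@H](O[Si](C)(C)C(C)(C)C)CC[C@@]2(C)[C@@H]1CC(=O)OCC | intermediate
24 | dibromomethane | BrCBr | starting material
25 | exocyclic methylene ester (3R,4S,5S,9R,10S) | C=C1CC[C@@H]2[C@@](C)(CO[Si](c3ccccc3)(c3ccccc3)C(C)(C)C)[C@H](O[Si](C)(C)C(C)(C)C)CC[C@@]2(C)[C@@H]1CC(=O)OCC | intermediate
26 | C12 aldehyde (3R,4S,5S,9R,10S) | C=C1CC[C@@H]2[C@@](C)(CO[Si](c3ccccc3)(c3ccccc3)C(C)(C)C)[C@H](O[Si](C)(C)C(C)(C)C)CC[C@@]2(C)[C@@H]1CC=O | intermediate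
27 | 1,1,1,3,3,3-hexafluoropropan-2-yl acrylate | C=CC(=O)OC(C(F)(F)F)C(F)(F)F | starting material
28 | (12R) Morita–Baylis–Hillman adduct, hexafluoroisopropyl ester | C=C1CC[C@@H]2[C@@](C)(CO[Si](c3ccccc3)(c3ccccc3)C(C)(C)C)[C@H](O[Si](C)(C)C(C)(C)C)CC[C@@]2(C)[C@@H]1C[C@@H](O)C(=C)C(=O)OC(C(F)(F)F)C(F)(F)F | intermediate
29 | allyl alcohol | C=CCO | starting material
30 | (12R) allyl 2-methylidene-3-hydroxy ester | C=C1CC[C@@H]2[C@@](C)(CO[Si](c3ccccc3)(c3ccccc3)C(C)(C)C)[C@H](O[Si](C)(C)C(C)(C)C)CC[C@@]2(C)[C@@H]1C[C@@H](O)C(=C)C(=O)OCC=C | intermediate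
31 | bis-silyl ether of the target (C3–OTBS, CH2OTBDPS) | C=C1CC[C@@H]2[C@@](C)(CO[Si](c3ccccc3)(c3ccccc3)C(C)(C)C)[C@H](O[Si](C)(C)C(C)(C)C)CC[C@@]2(C)[C@@H]1C[C@@H](O)C1=CCOC1=O | intermediate
32 | 3-[(1R)-1-hydroxy-2-[(1R,4aS,5S,6R,8aS)-6-hydroxy-5-(hydroxymethyl)-5,8a-dimethyl-2-methylidenedecahydronaphthalen-1-yl]ethyl]furan-2(5H)-one | C=C1CC[C@@H]2[C@@](C)(CO)[C@H](O)CC[C@@]2(C)[C@@H]1C[C@@H](O)C1=CCOC1=O | target

**Step count and risks**

Total step count: 16. Longest linear sequence: 15 steps (steps 1, 2, 3 and 5 to 16).

Steps most likely to fail: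

Step 5 (Proposed new method). The hindered enamine may add to the β,β-disubstituted C10 too slowly. Base-mediated background cyclisation without catalyst control, reversal of the 1,6-addition or oligomerisation of dienone 10 could then take over and erode the C5/C10 control. The fallback uses known chemistry, sets out from 7 and 10 and returns at 13. The guanidine-catalysed 1,6-addition is run alone and enone aldehyde 11 is isolated. Its aldehyde is condensed with one equivalent of pyrrolidine (4 Å sieves) to the pyrrolidine enamine of 11 F1. This is cyclised thermally (Stork enamine Michael addition, PhMe, 110 °C) and then hydrolysed and closed with aqueous AcOH/NaOAc (Robinson annulation conditions) to 13. Stereocontrol then rests on the C4 centre and the chair alone, and a minor C10 epimer would be removed by chromatography at 13.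

Step 7. Chemoselectivity may be lost: because the C3 ketone is flanked by the quaternary C4, 1,2-reduction of the C8 enone could compete. The fallback sets out from 15 and returns at 16. Both carbonyl groups are reduced (NaBH4, CeCl3·7H2O, MeOH, 0 °C) to the 3,8-diol F2 (C8 epimers), and the allylic C8 alcohol alone is re-oxidised with MnO2 (CH2Cl2, rt).

Step 13. Addition to this β-branched aldehyde may be slow or poorly face-selective, or the adduct may be diverted into dioxanone by-products. The fallback sets out from 26 and returns at 31, so steps 14 and 15 are not needed. Nozaki–Hiyama–Kishi coupling of 26 with 3-bromofuran-2(5H)-one (CrCl2, catalytic NiCl2, DMF) should give the silylated butenolide carbinol as a C12 epimer mixture F3. Dess–Martin oxidation gives the C12 ketone F4. Reduction with BH3·SMe2 and the (S)-2-methyl-CBS-oxazaborolidine catalyst (butenolide carbon as the large group) should return (12R)-31.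

**Further compounds**

F1 | step 5 | pyrrolidine enamine of 11 | C1CCN(C1)/C=C/[C@@](C)(CO[Si](c2ccccc2)(c2ccccc2)C(C)(C)C)C(CC/C(C)=C/C(C)=O)[N+](=O)[O-]
F2 | step 7 | 3,8-diol from 15 (C8 epimers; C3–OH equatorial) | OC1C=C[C@@H]2[C@@](C)(CO[Si](c3ccccc3)(c3ccccc3)C(C)(C)C)[C@H](O)CC[C@@]2(C)C1
F3 | step 13 | C12 epimer mixture of 31 | C=C1CC[C@@H]2[C@@](C)(CO[Si](c3ccccc3)(c3ccccc3)C(C)(C)C)[C@H](O[Si](C)(C)C(C)(C)C)CC[C@@]2(C)[C@@H]1CC(O)C1=CCOC1=O
F4 | step 13 | C12 ketone of 31 | C=C1CC[C@@H]2[C@@](C)(CO[Si](c3ccccc3)(c3ccccc3)C(C)(C)C)[C@H](O[Si](C)(C)C(C)(C)C)CC[C@@]2(C)[C@@H]1CC(=O)C1=CCOC1=O
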